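**Strategy.** The cis-decalin is cut so that C8–C9–C10–C5–C4–C3 (methylidene carbon, pyronylmethyl-bearing CH, angular-methyl carbon, ring-fusion CH, quaternary carbon, carbinol carbon) are the six ring carbons of 2-methoxy-3-methylphenol, its two oxygenated carbons being C8 and C9. One operation dearomatises this phenol to a chiral spiro-dioxolane dienone and adds ethene across its diene. This bonds C10 and C3 to the future C1–C2 unit and gives a bicyclo[2.2.2]octenone that already holds all of ring A and the quaternary C10. Vinyl addition and anionic oxy-Cope rearrangement later unfold it into the cis-decalin; an iodo-γ-pyrone is joined late by Negishi coupling.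

Key step: step 1

Remarks on the chemistry (assumptions)
- Decalin numbering (terpenoid style): C10 angular-methyl carbon, C5 ring-fusion CH, C4 quaternary carbon, C3 carbinol carbon, C1/C2 and C6/C7 methylenes, C8 methylidene carbon, C9 pyronylmethyl-bearing CH; β is the face of the C10 methyl. All decalins are cis-fused (5β-H, 10β-Me).
- Bicyclo[2.2.2]octenone numbering: C1 bridgehead CH next to the ketone C2, C3 former ketal carbon, C4 methyl-bearing bridgehead, C5=C6 alkene bridge, C7–C8 ethano bridge.
- 2-Methoxy-3-methylphenol (1) is taken as a catalogue compound.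
- 4-Methoxybenzyl chloromethyl ether is a known reagent, made just before use from 4-methoxybenzyl methylthiomethyl ether and sulfuryl chloride; acetic formic anhydride is prepared separately.

**Route**

Step 1
Reactants: 1 2-methoxy-3-methylphenol; 2 (2R,3R)-butane-2,3-diol; 3 ethene
Product: 6 spiroketal adduct (4'R,5'R)-1,4',5'-trimethylspiro[bicyclo[2.2.2]oct-5-ene-2,2'-[1,3]dioxolan]-3-one (bridgeheads as in the SMILES), via mixed ketal 4 (not isolated), via spiroketal dienone 5 (not isolated)
Conditions: PhI(OAc)2, 2 (excess), PPTS (cat.), 4 Å MS, CH2Cl2, −20 → 0 °C; then ethene (60 bar), 40 °C, autoclave; chromatographic separation of the two ketal diastereomers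
Reagents that add atoms: none
Why: Proposed new method: two-electron oxidation of the phenol on iodine(III) gives a phenoxenium-type cation that the diol captures at the methoxy-bearing carbon (mixed ketal 4); acid-promoted loss of methanol and attack of the second hydroxyl on the same carbon closes the dioxolane (five-membered O,O-ketal, formally a 5-exo attack on the dienyl cation), and the 2,4-dienone 5 then takes up ethene in a concerted, suprafacial [4+2] cycloaddition that closes the six-membered carbocycle of the bicyclo[2.2.2]octenone. The closest known reaction type is the in situ generation and Diels–Alder trapping of masked o-benzoquinones (6,6-dialkoxycyclohexa-2,4-dienones) made by oxidising 2-alkoxyphenols, here extended to an unactivated alkene under pressure and to a C2-symmetric diol as ketal donor. The two new stereocentres are the bridgeheads (methyl-bearing carbon and the CH next to the ketone); their relative configuration is fixed by the bicycle and their absolute sense depends only on which diene face ethene takes, the faces being made diastereotopic by the trans-dimethyl dioxolane (the spiro carbon is not stereogenic because the diol is C2-symmetric). Regiochemistry does not arise with ethene; the selectivity needed is cycloaddition over dimerisation of 5, which the methyl on the diene terminus next to the spiro carbon, high ethene pressure and dilution should secure. Face selectivity is expected to be modest and its sense cannot be predicted with confidence, so both diastereomeric ketals are to be separated and the one with the bridgehead configuration shown is carried on.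

Step 2
Reactants: 6 spiroketal adduct
Product: 7 (1S,4S)-4-methylbicyclo[2.2.2]oct-5-en-2-one
Conditions: SmI2 (excess), MeOH, THF, −78 → 0 °C
Reagents that add atoms: none
Why: Samarium(II)-mediated reductive cleavage of α-alkoxy ketones removes both ketal C–O bonds in turn, the samarium enolate being protonated by methanol, and leaves the bridgehead centres untouched.

Step 3
Reactants: 7 (1S,4S)-4-methylbicyclo[2.2.2]oct-5-en-2-one
Product: 8 3-[(4-methoxybenzyloxy)methyl] derivative of 7, side chain syn to the C5=C6 bridge
Conditions: LDA, THF, −78 °C; 4-methoxybenzyl chloromethyl ether, −78 → −40 °C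
Reagents that add atoms: 4-methoxybenzyl chloromethyl ether, COc1ccc(COCCl)cc1
Why: Kinetic enolate alkylation (SN2 on a reactive α-chloro ether): C3 is the only enolisable position because C1 is a bridgehead, and the electrophile should enter syn to the C5=C6 bridge, whose in-plane vinyl hydrogens shield the enolate less than the ethano hydrogens do.

Step 4
Reactants: 8 alkylated ketone (side chain syn to C5=C6)
Product: 9 C3 epimer of 8, side chain syn to the C7–C8 ethano bridge
Conditions: LDA, THF, −78 °C; then 2,6-di-tert-butyl-4-methylphenol, −78 °C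
Reagents that add atoms: none
Why: Kinetic protonation of the lithium enolate: the bulky phenol should deliver the proton on the same less hindered face next to the C5=C6 bridge, which forces the side chain to the ethano side, and −78 °C should suppress β-elimination of the alkoxide.

Step 5
Reactants: 9 epimerised ketone
Product: 10 tertiary carbinol with 2-vinyl syn to the C5=C6 bridge and 2-hydroxyl syn to the ethano bridge
Conditions: CH2=CHMgBr, CeCl3, THF, −78 °C
Reagents that add atoms: vinylmagnesium bromide, C=C[Mg]Br
Why: 1,2-Addition of an organocerium reagent (which suppresses enolisation and β-elimination) should occur on the carbonyl face next to the C5=C6 bridge, anti to the C3 substituent, so the vinyl group ends up syn to the ring alkene at the new carbinol centre.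

Step 6
Reactants: 10 vinyl carbinol
Product: 12 cis-octalone 9α-[(4-methoxybenzyloxy)methyl]-10β-methyl-5βH-decal-3-en-8-one, via potassium enolate 11 (not isolated)
Conditions: KH, 18-crown-6, THF, 0 → 25 °C; then AcOH, −78 °C
Reagents that add atoms: none
Why: Anionic oxy-Cope rearrangement ([3,3]-sigmatropic shift of the potassium 1,5-dien-3-olate in the boat-like geometry the bicycle enforces): the new C5–C6 bond forms on the outer face of the ring alkene, so the C5 hydrogen becomes cis to the C10 methyl, and protonation of the enolate gives the cis-octalone with C9 unchanged.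

Step 7
Reactants: 12 cis-octalone
Product: 13 8,8-ethylenedioxy ketal of 12
Conditions: TMSOCH2CH2OTMS, TMSOTf (cat.), CH2Cl2, −78 → −20 °C
Reagents that add atoms: 1,2-bis(trimethylsilyloxy)ethane, C[Si](C)(C)OCCO[Si](C)(C)C
Why: Noyori ketalisation protects the ring-B ketone under non-aqueous, low-temperature conditions that leave the PMB ether and the C9 centre alone.

Step 8
Reactants: 13 ketal alkene
Product: 15 8,8-ethylenedioxy-9α-[(4-methoxybenzyloxy)methyl]-10β-methyl-5βH-decalin-3β-ol, via alkylborane 14 (not isolated)
Conditions: 9-BBN, THF, 65 °C; then NaOH, H2O2, 0 → 25 °C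
Reagents that add atoms: hydrogen peroxide, OO
Why: Hydroboration–oxidation: the bulky borane should place boron on C3, the alkene carbon remote from the ring-fusion methine, by syn addition on the convex β-face, and oxidation proceeds with retention; the carbinol configuration is lost in the next step.

Step 9
Reactants: 15 ring-A alcohol
Product: 16 8,8-ethylenedioxy-9α-[(4-methoxybenzyloxy)methyl]-10β-methyl-5βH-decalin-3-one
Conditions: Dess–Martin periodinane, NaHCO3, CH2Cl2, 0 → 25 °C
Reagents that add atoms: none
Why: Dess–Martin oxidation converts the secondary alcohol to the ketone under buffered, neutral conditions.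

Step 10
Reactants: 16 ring-A ketone
Product: 17 4α-(3-methylbut-2-enyl) derivative of 16 (4β-H)
Conditions: KH, THF, 25 °C; BEt3; prenyl bromide, 0 → 25 °C
Reagents that add atoms: 1-bromo-3-methylbut-2-ene, CC(C)=CCBr
Why: Alkylation of the equilibrated potassium enolate, tamed as its enoxytriethylborate against polyalkylation: cis-fused 3-decalones are expected to enolise toward the ring fusion (as A/B-cis 3-oxo steroids do), so the allylic bromide should react at C4; the C4 configuration is immaterial because the centre is re-enolised next.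

Step 11
Reactants: 17 4-prenyl ketone
Product: 18 4β-methyl-4α-(3-methylbut-2-enyl) ketone
Conditions: KOt-Bu, t-BuOH/THF, 0 °C; MeI
Reagents that add atoms: iodomethane, CI
Why: Alkylation of the more substituted enolate formed under equilibrating conditions: iodomethane should approach C4 axially on the convex β-face, anti to the pseudo-axial C5–C6 bond and away from ring B, which sets the quaternary centre as 4β-methyl/4α-prenyl.

Step 12
Reactants: 18 quaternary ketone
Product: 19 3α-alcohol 8,8-ethylenedioxy-9α-[(4-methoxybenzyloxy)methyl]-4β,10β-dimethyl-4α-(3-methylbut-2-enyl)-5βH-decalin-3α-ol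
Conditions: L-Selectride, THF, −78 °C
Reagents that add atoms: none
Why: Reduction with a bulky borohydride: the α-face of the C3 carbonyl is blocked by the axial C5–C6 bond and the concave ring B, so hydride should add from the β-face and give the 3α (axial) alcohol cis to the prenyl group.

Step 13
Reactants: 19 ketal alcohol
Product: 20 3α-hydroxy-9α-[(4-methoxybenzyloxy)methyl]-4β,10β-dimethyl-4α-(3-methylbut-2-enyl)-5βH-decalin-8-one
Conditions: PPTS, acetone/H2O, 50 °C
Reagents that add atoms: water, O
Why: Mild acid-catalysed hydrolysis (transketalisation to acetone) of the dioxolane, under conditions that should neither add the C3 hydroxyl to the prenyl alkene nor epimerise C9.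

Step 14
Reactants: 20 keto alcohol
Product: 21 3α-triethylsilyl ether of 20
Conditions: TESOTf, 2,6-lutidine, CH2Cl2, −78 °C
Reagents that add atoms: triethylsilyl trifluoromethanesulfonate, CC[Si](CC)(CC)OS(=O)(=O)C(F)(F)F
Why: Silylation of a hindered secondary alcohol with a silyl triflate; at −78 °C it is much faster than enol-silane formation at the ring-B ketone.

Step 15
Reactants: 21 silyl ether
Product: 22 4α-(3-hydroxy-3-methylbutyl) ketone
Conditions: Co(acac)2 (cat.), PhSiH3, O2 (1 atm), THF, 25 °C
Reagents that add atoms: dioxygen, O=O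
Why: Mukaiyama hydration (cobalt-catalysed hydrogen-atom transfer to the trisubstituted alkene, capture of the tertiary radical by O2, reduction of the peroxide) places the hydroxyl on the dimethyl-substituted carbon with Markovnikov selectivity.

Step 16
Reactants: 22 hydroxy ketone
Product: 23 8-methylidene compound 4α-(3-hydroxy-3-methylbutyl)-9α-[(4-methoxybenzyloxy)methyl]-4β,10β-dimethyl-8-methylidene-3α-triethylsilyloxy-5βH-decalin
Conditions: Zn, CH2Br2, TiCl4, THF/CH2Cl2, 0 → 25 °C
Reagents that add atoms: dibromomethane, BrCBr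
Why: Takai–Lombardo methylenation with a non-basic reagent, chosen because it olefinates hindered, enolisable ketones without epimerising C9 or eliminating the β-alkoxy group; excess reagent allows for the free tertiary alcohol.

Step 17
Reactants: 23 tertiary alcohol
Product: 24 tertiary formate of 23
Conditions: acetic formic anhydride, pyridine, DMAP (cat.), CH2Cl2, 0 → 25 °C
Reagents that add atoms: acetic formic anhydride, CC(=O)OC=O
Why: Acylation with a mixed anhydride under nucleophilic catalysis: the tertiary alcohol is the only free hydroxyl and the formyl group is transferred in preference to acetyl.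

Step 18
Reactants: 24 formate PMB ether
Product: 25 9α-hydroxymethyl compound
Conditions: DDQ, CH2Cl2/pH 7 buffer, 0 °C
Reagents that add atoms: none
Why: Oxidative PMB cleavage by DDQ (hydride abstraction, hydrolysis of the oxocarbenium ion) under buffered conditions that spare the formate, the silyl ether and the 1,1-disubstituted alkene.

Step 19
Reactants: 25 primary alcohol
Product: 26 9α-iodomethyl compound
Conditions: I2, PPh3, imidazole, CH2Cl2, 0 → 25 °C
Reagents that add atoms: iodine, II
Why: Appel-type iodination of the β-branched primary alcohol by SN2 displacement of the oxyphosphonium group.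

Step 20
Reactants: 27 methyl acetoacetate; 28 malonyl dichloride
Product: 29 methyl 4-hydroxy-2-methyl-6-oxo-6H-pyran-3-carboxylate
Conditions: CH2Cl2, 0 → 40 °C (HCl evolution)
Reagents that add atoms: none
Why: C-Acylation of the β-keto ester by the bis-acid chloride followed by O-acylative ring closure of the enol (the malonyl chloride synthesis of 4-hydroxy-2-pyranones) delivers the ring with ester and methyl in place.

Step 21
Reactants: 29 hydroxypyranone
Product: 30 methyl 4-hydroxy-5-iodo-2-methyl-6-oxo-6H-pyran-3-carboxylate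
Conditions: NIS, MeCN, 25 °C
Reagents that add atoms: N-iodosuccinimide, O=C1CCC(=O)N1I
Why: Electrophilic iodination at C5, the nucleophilic carbon between the enol and the lactone carbonyl of a 4-hydroxy-2-pyranone.

Step 22
Reactants: 30 iodo-hydroxypyranone
Product: 31 methyl 5-iodo-6-methoxy-2-methyl-4-oxo-4H-pyran-3-carboxylate
Conditions: MeOTf, 2,6-di-tert-butyl-4-methylpyridine, CH2Cl2, 0 → 25 °C
Reagents that add atoms: methyl trifluoromethanesulfonate, COS(=O)(=O)C(F)(F)F
Why: O-Methylation with a hard methylating agent is known to take place at the lactone carbonyl oxygen of 4-hydroxy-2-pyranones (the 4-OH here being tied up by hydrogen bonding to the ester), so loss of the proton gives the 2-methoxy-4-pyranone instead of the 4-methoxy-2-pyranone.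

Step 23
Reactants: 26 9α-iodomethyl compound; 31 iodo-γ-pyranone
Product: 33 triethylsilyl ether of the target, via alkylzinc iodide 32 (not isolated)
Conditions: Zn dust (TMSCl-activated), LiCl, THF, 40 °C; then 31, Pd(OAc)2 (cat.), SPhos (cat.), THF, 25 → 40 °C
Reagents that add atoms: none
Why: Negishi sp3–sp2 cross-coupling: LiCl-assisted zinc insertion into the primary iodide gives an alkylzinc reagent that tolerates the formate, silyl ether and ester, and a bulky biarylphosphine should make reductive elimination outrun β-hydride elimination.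

Step 24
Reactants: 33 triethylsilyl ether of the target
Product: 34 target CNP0292250.1
Conditions: HF·pyridine, pyridine/THF, 0 → 25 °C
Reagents that add atoms: none
Why: Fluoride-mediated cleavage of the triethylsilyl ether under buffered conditions that leave the formate, the methyl ester, the methoxypyranone and the methylidene group intact.

**Compound list**

1 | 2-methoxy-3-methylphenol | COc1c(C)cccc1O | starting material
2 | (2R,3R)-butane-2,3-diol | C[C@@H](O)[C@@H](C)O | starting material
3 | ethene | C=C | starting material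
4 | 6-[(2R,3R)-3-hydroxybutan-2-yl]oxy-6-methoxy-5-methylcyclohexa-2,4-dien-1-one (mixed ketal, both ketal epimers) | COC1(O[C@H](C)[C@@H](C)O)C(C)=CC=CC1=O | intermediate (not isolated)
5 | (2R,3R)-2,3,6-trimethyl-1,4-dioxaspiro[4.5]deca-6,8-dien-10-one | O=C1C=CC=C(C)C12O[C@H](C)[C@@H](C)O2 | intermediate (not isolated)
6 | (4'R,5'R)-1,4',5'-trimethylspiro[bicyclo[2.2.2]oct-5-ene-2,2'-[1,3]dioxolan]-3-one, bridgeheads as shown | O=C1[C@H]2CC[C@](C)(C=C2)C13O[C@H](C)[C@@H](C)O3 | intermediate
7 | (1S,4S)-4-methylbicyclo[2.2.2]oct-5-en-2-one | O=C1[C@H]2CC[C@](C)(C=C2)C1 | intermediate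
8 | 3-[(4-methoxybenzyloxy)methyl] derivative of 7, side chain syn to C5=C6 | O=C1[C@H]2CC[C@](C)(C=C2)[C@@H]1COCc1ccc(OC)cc1 | intermediate
9 | C3 epimer of 8, side chain syn to the ethano bridge | O=C1[C@H]2CC[C@](C)(C=C2)[C@H]1COCc1ccc(OC)cc1 | intermediate
10 | 2-vinyl carbinol from 9 (vinyl syn to C5=C6, OH syn to ethano bridge) | O[C@@]1(C=C)[C@H]2CC[C@](C)(C=C2)[C@H]1COCc1ccc(OC)cc1 | intermediate
11 | potassium 7,8-enolate of 12 | [K+].[O-]C1=CC[C@H]2C=CCC[C@@]2(C)[C@H]1COCc1ccc(OC)cc1 | intermediate (not isolated)
12 | 9α-[(4-methoxybenzyloxy)methyl]-10β-methyl-5βH-decal-3-en-8-one | O=C1CC[C@H]2C=CCC[C@@]2(C)[C@H]1COCc1ccc(OC)cc1 | intermediate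
13 | 8,8-ethylenedioxy ketal of 12 | C1COC2(O1)CC[C@H]3C=CCC[C@@]3(C)[C@H]2COCc1ccc(OC)cc1 | intermediate
14 | 3β-(9-borabicyclo[3.3.1]nonan-9-yl) adduct of 13 | C1COC2(O1)CC[C@H]3C[C@H](B4C5CCCC4CCC5)CC[C@@]3(C)[C@H]2COCc1ccc(OC)cc1 | intermediate (not isolated)
15 | 8,8-ethylenedioxy-9α-[(4-methoxybenzyloxy)methyl]-10β-methyl-5βH-decalin-3β-ol | C1COC2(O1)CC[C@H]3C[C@H](O)CC[C@@]3(C)[C@H]2COCc1ccc(OC)cc1 | intermediate
16 | corresponding decalin-3-one | C1COC2(O1)CC[C@H]3CC(=O)CC[C@@]3(C)[C@H]2COCc1ccc(OC)cc1 | intermediate
17 | 4α-(3-methylbut-2-enyl) ketone | C1COC2(O1)CC[C@H]3[C@@H](CC=C(C)C)C(=O)CC[C@@]3(C)[C@H]2COCc1ccc(OC)cc1 | intermediate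
18 | 4β-methyl-4α-(3-methylbut-2-enyl) ketone | C1COC2(O1)CC[C@H]3[C@@](C)(CC=C(C)C)C(=O)CC[C@@]3(C)[C@H]2COCc1ccc(OC)cc1 | intermediate
19 | corresponding 3α-alcohol | C1COC2(O1)CC[C@H]3[C@@](C)(CC=C(C)C)[C@@H](O)CC[C@@]3(C)[C@H]2COCc1ccc(OC)cc1 | intermediate
20 | 3α-hydroxy-8-ketone | O=C1CC[C@H]2[C@@](C)(CC=C(C)C)[C@@H](O)CC[C@@]2(C)[C@H]1COCc1ccc(OC)cc1 | intermediate
21 | 3α-triethylsilyl ether of 20 | O=C1CC[C@H]2[C@@](C)(CC=C(C)C)[C@@H](O[Si](CC)(CC)CC)CC[C@@]2(C)[C@H]1COCc1ccc(OC)cc1 | intermediate
22 | 4α-(3-hydroxy-3-methylbutyl) ketone | O=C1CC[C@H]2[C@@](C)(CCC(C)(C)O)[C@@H](O[Si](CC)(CC)CC)CC[C@@]2(C)[C@H]1COCc1ccc(OC)cc1 | intermediate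
23 | 8-methylidene tertiary alcohol | C=C1CC[C@H]2[C@@](C)(CCC(C)(C)O)[C@@H](O[Si](CC)(CC)CC)CC[C@@]2(C)[C@H]1COCc1ccc(OC)cc1 | intermediate
24 | tertiary formate of 23 | C=C1CC[C@H]2[C@@](C)(CCC(C)(C)OC=O)[C@@H](O[Si](CC)(CC)CC)CC[C@@]2(C)[C@H]1COCc1ccc(OC)cc1 | intermediate
25 | 9α-hydroxymethyl compound | C=C1CC[C@H]2[C@@](C)(CCC(C)(C)OC=O)[C@@H](O[Si](CC)(CC)CC)CC[C@@]2(C)[C@H]1CO | intermediate
26 | 9α-iodomethyl compound | C=C1CC[C@H]2[C@@](C)(CCC(C)(C)OC=O)[C@@H](O[Si](CC)(CC)CC)CC[C@@]2(C)[C@H]1CI | intermediate
27 | methyl acetoacetate | CC(=O)CC(=O)OC | starting material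
28 | malonyl dichloride | O=C(Cl)CC(=O)Cl | starting material
29 | methyl 4-hydroxy-2-methyl-6-oxo-6H-pyran-3-carboxylate | COC(=O)c1c(C)oc(=O)cc1O | intermediate
30 | methyl 4-hydroxy-5-iodo-2-methyl-6-oxo-6H-pyran-3-carboxylate | COC(=O)c1c(C)oc(=O)c(I)c1O | intermediate
31 | methyl 5-iodo-6-methoxy-2-methyl-4-oxo-4H-pyran-3-carboxylate | COC(=O)c1c(C)oc(OC)c(I)c1=O | intermediate
32 | alkylzinc iodide from 26 | C=C1CC[C@H]2[C@@](C)(CCC(C)(C)OC=O)[C@@H](O[Si](CC)(CC)CC)CC[C@@]2(C)[C@H]1C[Zn]I | intermediate (not isolated)
33 | 3α-triethylsilyl ether of the target | C=C1CC[C@H]2[C@@](C)(CCC(C)(C)OC=O)[C@@H](O[Si](CC)(CC)CC)CC[C@@]2(C)[C@H]1Cc1c(OC)oc(C)c(C(=O)OC)c1=O | intermediate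
34 | CNP0292250.1 | C=C1CC[C@H]2[C@@](C)(CCC(C)(C)OC=O)[C@@H](O)CC[C@@]2(C)[C@H]1Cc1c(OC)oc(C)c(C(=O)OC)c1=O | target

**Step count**

Total: 24 steps (21 in the main line, 3 for the pyranone). Longest linear sequence: 21 steps (steps 1–19, 23, 24).

**Steps most likely to fail**

Step 1. Ethene may react too slowly, so that the dienone dimerises or decomposes first; exchange of methanol for the diol may stop at the mixed ketal; and the face selectivity may be poor or favour the other diastereomer. The fallback sets out from 1 and returns at 7 using known dimethyl-ketal chemistry. Compound 1 is oxidised with PhI(OAc)2 in methanol in the presence of excess phenyl vinyl sulfone, a classical ethene equivalent, to give racemic 3,3-dimethoxy-4-methyl-7-(phenylsulfonyl)bicyclo[2.2.2]oct-5-en-2-one F1 (regio- and endo/exo isomers converge later). SmI2/MeOH removes both methoxy groups to give racemic 4-methyl-7-(phenylsulfonyl)bicyclo[2.2.2]oct-5-en-2-one F2. Buffered sodium amalgam (Na2HPO4, MeOH, −20 °C) cleaves the sulfonyl group to give racemic 4-methylbicyclo[2.2.2]oct-5-en-2-one F3. Ketalisation of F3 with diol 2 (TsOH, benzene, Dean–Stark) gives two diastereomeric ketals; after chromatographic separation, the (2R,3R)-butane-2,3-diyl ketal of the (1S,4S)-ketone F4 is hydrolysed (aq. HCl, acetone) to 7.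

Step 10. Enolisation may go toward C2 instead of C4, and polyalkylation may follow. The fallback sets out from 16 and returns at 18, using that same enolisation preference to block C2. Palladium-catalysed aerobic dehydrogenation (Pd(TFA)2, DMSO, O2, EtOAc, 60 °C) gives the 1-en-3-one (8,8-ethylenedioxy-9α-[(4-methoxybenzyloxy)methyl]-10β-methyl-5βH-decal-1-en-3-one) F5, in which C4 is the only enolisable carbon. LDA then prenyl bromide gives the 4α-prenyl enone F6, and LDA then MeI gives the 4β-methyl-4α-prenyl enone F7. Copper hydride conjugate reduction (Stryker's reagent, benzene, 25 °C) saturates C1=C2 and gives 18.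

Step 23. Protodezincation, or β-hydride elimination from the alkylpalladium intermediate, may outrun C–C bond formation with the hindered iodopyranone. The fallback sets out from 25 (with 31) and returns at 33 by carbonyl addition. Dess–Martin oxidation of 25 gives the 9α-carbaldehyde F8. Iodine–magnesium exchange on 31 (i-PrMgCl·LiCl, THF, −78 °C) gives the pyranylmagnesium chloride F9, which adds to F8 at −78 °C to give the secondary carbinol F10 (either epimer serves). Its O-phenyl thionocarbonate F11 (PhOC(S)Cl, pyridine, DMAP) is reduced under Barton–McCombie conditions (Bu3SnH, AIBN, toluene, 80 °C) to 33.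

**Further compounds**

F1 | step 1 | racemic 3,3-dimethoxy-4-methyl-7-(phenylsulfonyl)bicyclo[2.2.2]oct-5-en-2-one | COC1(OC)C(=O)C2C=CC1(C)CC2S(=O)(=O)c1ccccc1
F2 | step 1 | racemic 4-methyl-7-(phenylsulfonyl)bicyclo[2.2.2]oct-5-en-2-one | O=C1CC2(C)C=CC1C(S(=O)(=O)c1ccccc1)C2
F3 | step 1 | racemic 4-methylbicyclo[2.2.2]oct-5-en-2-one | O=C1CC2(C)CCC1C=C2
F4 | step 1 | (2R,3R)-butane-2,3-diyl ketal of (1S,4S)-4-methylbicyclo[2.2.2]oct-5-en-2-one | C12(O[C@H](C)[C@@H](C)O1)[C@H]1CC[C@](C)(C=C1)C2
F5 | step 10 | 8,8-ethylenedioxy-9α-[(4-methoxybenzyloxy)methyl]-10β-methyl-5βH-decal-1-en-3-one | C1COC2(O1)CC[C@H]3CC(=O)C=C[C@@]3(C)[C@H]2COCc1ccc(OC)cc1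
F6 | step 10 | 4α-(3-methylbut-2-enyl) derivative of F5 | C1COC2(O1)CC[C@H]3[C@@H](CC=C(C)C)C(=O)C=C[C@@]3(C)[C@H]2COCc1ccc(OC)cc1
F7 | step 10 | 4β-methyl-4α-(3-methylbut-2-enyl) derivative of F5 | C1COC2(O1)CC[C@H]3[C@@](C)(CC=C(C)C)C(=O)C=C[C@@]3(C)[C@H]2COCc1ccc(OC)cc1
F8 | step 23 | 9α-carbaldehyde from 25 | C=C1CC[C@H]2[C@@](C)(CCC(C)(C)OC=O)[C@@H](O[Si](CC)(CC)CC)CC[C@@]2(C)[C@H]1C=O
F9 | step 23 | [5-(methoxycarbonyl)-2-methoxy-6-methyl-4-oxo-4H-pyran-3-yl]magnesium chloride | COC(=O)c1c(C)oc(OC)c([Mg]Cl)c1=O
F10 | step 23 | pyranyl carbinol from F8 and F9 (both carbinol epimers) | C=C1CC[C@H]2[C@@](C)(CCC(C)(C)OC=O)[C@@H](O[Si](CC)(CC)CC)CC[C@@]2(C)[C@H]1C(O)c1c(OC)oc(C)c(C(=O)OC)c1=O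
F11 | step 23 | O-phenyl thionocarbonate of F10 | C=C1CC[C@H]2[C@@](C)(CCC(C)(C)OC=O)[C@@H](O[Si](CC)(CC)CC)CC[C@@]2(C)[C@H]1C(OC(=S)Oc1ccccc1)c1c(OC)oc(C)c(C(=O)OC)c1=O
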